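The target is a longipinenone: a cyclobutane (C4, C5, C10, C9) spanned by the enone bridge C6(=O)–C7=C8 and by the C3–C2–C1–C11 chain. Everything rests on the fact that carbonyl C6 sits on cyclobutane carbon C5: the cyclohexenone ring C4–C5–C6–C7–C8–C9 is therefore made by a Tiffeneau–Demjanov one-carbon expansion of the cyclopentene ring of a norbornene, in which the one-carbon bridge C4 shifts from carbinol carbon C6 to the endo-diazonium carbon C5. This single shift closes the cyclobutane, enlarges the ring and unveils the enone. The norbornene, with seven-membered ring and both esters in place, comes from an intramolecular Diels–Alder reaction of a silyloxycyclopentadiene with a tethered (E)-nitroalkene.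

Key step: step 14

Remark (atom labels used throughout): C1 = CH–O-tigloyl, C2 = CH2, C3 = CH–O-senecioyl, C4 = C(CH3) of the cyclobutane, C5 = cyclobutane CH next to the ketone, C6 = C=O, C7 = CH=, C8 = C(CH3)=, C9 = allylic cyclobutane CH, C10 = cyclobutane CH bonded to C11, C11 = C(CH3)2.

Assumption: in step 1 the (R)-configured ligand is taken to deliver the (R)-carbinol, as is usual for this catalyst class when the alkyl residue outranks allyl; should the sense be opposite, the mirror-image ligand is used.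

Step 1
Reactants: 1 2,2-dimethylpropane-1,3-diol (in excess); 2 allyl acetate
Product: 3 (3R)-2,2-dimethylhex-5-ene-1,3-diol
Conditions: [Ir(cod)Cl]2 (cat.), (R)-BINAP, 4-chloro-3-nitrobenzoic acid (cat.), Cs2CO3 (cat.), THF, 100 °C
Reagents that add atoms: none
Why: Iridium-catalysed transfer-hydrogenative carbonyl allylation from the alcohol oxidation level: one primary alcohol is dehydrogenated in situ and the chiral π-allyl iridium complex adds to the transient aldehyde, the ligand setting C1 as (R), while the excess of diol should suppress double allylation.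

Step 2
Reactants: 3 (3R)-2,2-dimethylhex-5-ene-1,3-diol
Product: 4 (4R)-2,2,5,5-tetramethyl-4-(prop-2-en-1-yl)-1,3-dioxane
Conditions: Me2C(OMe)2, PPTS (cat.), CH2Cl2, rt
Reagents that add atoms: 2,2-dimethoxypropane COC(C)(C)OC
Why: Acid-catalysed transketalisation (acetonide formation) ties the 1,3-diol into a six-membered acetal without touching the stereocentre.

Step 3
Reactants: 4 (4R)-2,2,5,5-tetramethyl-4-(prop-2-en-1-yl)-1,3-dioxane
Product: 6 2-[(4R)-2,2,5,5-tetramethyl-1,3-dioxan-4-yl]acetaldehyde, via ozonide 5 (not isolated)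
Conditions: O3, CH2Cl2, −78 °C; then Me2S, −78 °C → rt
Reagents that add atoms: ozone [O-][O+]=O
Why: Ozonolysis with reductive work-up cleaves the only alkene to the β-alkoxy aldehyde; the acetonide is inert.

Step 4
Reactants: 7 3-methylcyclopent-2-en-1-one
Product: 9 1-methyl-3-(trimethylsilyloxy)cyclopenta-1,3-diene, via lithium dienolate 8 (not isolated)
Conditions: LiN(iPr)2, THF, −78 °C; then Me3SiCl, −78 → 0 °C (used at once)
Reagents that add atoms: chlorotrimethylsilane C[Si](C)(C)Cl
Why: Kinetic α′-deprotonation of the enone and O-silylation give the cross-conjugated silyl dienol ether (silyl enol ether formation).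

Step 5
Reactants: 6 2-[(4R)-2,2,5,5-tetramethyl-1,3-dioxan-4-yl]acetaldehyde; 9 1-methyl-3-(trimethylsilyloxy)cyclopenta-1,3-diene
Product: 10 5-{(1R)-1-hydroxy-2-[(4R)-2,2,5,5-tetramethyl-1,3-dioxan-4-yl]ethyl}-3-methylcyclopent-2-en-1-one (both epimers at ring C5)
Conditions: BF3·OEt2, CH2Cl2, −78 °C; aq. NaHCO3
Reagents that add atoms: none
Why: Mukaiyama aldol addition through an open transition state, in which dipole-minimised 1,3-induction from the β-alkoxy stereocentre C1 (bulky CMe2 residue) should set the new carbinol C3 1,3-anti; the epimeric ring carbon C4 is erased in step 6.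

Step 6
Reactants: 10 aldol adduct
Product: 12 (5S)-5-{(1R)-1-hydroxy-2-[(4R)-2,2,5,5-tetramethyl-1,3-dioxan-4-yl]ethyl}-3,5-dimethylcyclopent-2-en-1-one, via dilithium alkoxide dienolate 11 (not isolated)
Conditions: LiN(iPr)2 (2.5 equiv), THF, −78 → −40 °C; MeI, DMPU, −78 → −30 °C; AcOH quench at −78 °C
Reagents that add atoms: iodomethane CI
Why: Fráter–Seebach alkylation: in the lithium-chelated alkoxide enolate the electrophile attacks C4 on the face away from the C2 chain of the carbinol carbon, so the new methyl is anti to the C3 hydroxyl and the quaternary centre C4 is set from C3.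

Step 7
Reactants: 12 hydroxy enone; 13 3-methylbut-2-enoyl chloride
Product: 14 (1R)-1-[(1S)-1,4-dimethyl-2-oxocyclopent-3-en-1-yl]-2-[(4R)-2,2,5,5-tetramethyl-1,3-dioxan-4-yl]ethyl 3-methylbut-2-enoate
Conditions: pyridine, DMAP (cat.), CH2Cl2, 0 °C → rt
Reagents that add atoms: none
Why: DMAP-catalysed acylation installs the senecioate on the C3 hydroxyl; the weak base avoids deconjugation, and β-elimination is impossible because C4 is quaternary.

Step 8
Reactants: 14 senecioate acetonide
Product: 15 (1R,3R)-1-[(1S)-1,4-dimethyl-2-oxocyclopent-3-en-1-yl]-3,5-dihydroxy-4,4-dimethylpentyl 3-methylbut-2-enoate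
Conditions: 1 M HCl, THF, rt
Reagents that add atoms: none
Why: Acid hydrolysis of the acetonide frees the C1 and C10 hydroxyls under conditions that leave the ester and enone intact.

Step 9
Reactants: 15 diol
Product: 16 (1R,3R)-1-[(1S)-1,4-dimethyl-2-oxocyclopent-3-en-1-yl]-3-hydroxy-4,4-dimethyl-5-oxopentyl 3-methylbut-2-enoate
Conditions: TEMPO (cat.), PhI(OAc)2, CH2Cl2, rt
Reagents that add atoms: none
Why: Oxoammonium (TEMPO) oxidation is chemoselective for the primary C10 alcohol over the hindered secondary C1 alcohol, and the aldehyde cannot enolise because C11 is quaternary.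

Step 10
Reactants: 16 hydroxy aldehyde; 17 (E)-2-methylbut-2-enoyl chloride (tigloyl chloride)
Product: 18 (3R,5R)-5-[(1S)-1,4-dimethyl-2-oxocyclopent-3-en-1-yl]-2,2-dimethyl-5-[(3-methylbut-2-enoyl)oxy]-1-oxopentan-3-yl (2E)-2-methylbut-2-enoate
Conditions: pyridine, DMAP, CH2Cl2, 0 °C → rt
Reagents that add atoms: none
Why: DMAP-catalysed acylation places the tiglate on the C1 hydroxyl, so that both esters of the target are carried from here on.

Step 11
Reactants: 18 diester aldehyde
Product: 21 (1E,4R,6R)-6-[(1S)-1,4-dimethyl-2-oxocyclopent-3-en-1-yl]-3,3-dimethyl-6-[(3-methylbut-2-enoyl)oxy]-1-nitrohex-1-en-4-yl (2E)-2-methylbut-2-enoate, via nitro alcohol 19 (not isolated), via mesylate 20 (not isolated)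
Conditions: MeNO2, tetramethylguanidine (cat.), THF, 0 °C; then MsCl, Et3N, CH2Cl2, −20 → 0 °C
Reagents that add atoms: nitromethane C[N+](=O)[O-]
Why: Henry (nitroaldol) addition to the non-enolisable aldehyde followed by mesylation and E1cB elimination gives the thermodynamically preferred (E)-nitroalkene, which has no γ-hydrogen and so cannot deconjugate.

Step 12
Reactants: 21 nitroalkene enone
Product: 23 Diels–Alder adduct (norbornene with bridgehead OSi(tBu)Me2 on C6, endo-NO2 on C5, C10–C11 bond exo, C4 as one-carbon bridge with CH3 over the C7=C8 bridge), via silyloxycyclopentadiene 22 (not isolated)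
Conditions: TBSOTf, Et3N, CH2Cl2, 0 °C → rt; then toluene, 80 °C
Reagents that add atoms: tert-butyldimethylsilyl trifluoromethanesulfonate CC(C)(C)[Si](C)(C)OS(=O)(=O)C(F)(F)F
Why: Soft enolisation at the γ-position of the α′-blocked enone should give, under equilibrating conditions, the endocyclic 1-silyloxy-3-methylcyclopentadiene, which undergoes an intramolecular Diels–Alder reaction in which the tether on C4 fixes the diene face and forces C11 exo, the E geometry then places NO2 endo on C5, and matched polarity (nucleophilic terminus C9 to electrophilic C10, nitro carbon C5 to silyloxy carbon C6) fixes the regiochemistry, so C5, C6, C9 and C10 are all set from C4.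

Step 13
Reactants: 23 nitro cycloadduct
Product: 24 endo-amine (NH2 in place of NO2 on C5)
Conditions: Zn dust, AcOH, THF, rt
Reagents that add atoms: none
Why: Dissolving-metal reduction of the secondary nitro group to the amine proceeds with retention at C5 under acidic conditions that cannot epimerise it and that leave the alkene, the esters and the silyl ether untouched.

Step 14
Reactants: 24 endo-amine
Product: 26 target CNP0257816.1, via diazonium acetate 25 (not isolated)
Conditions: NaNO2, AcOH/H2O, 0 °C → rt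
Reagents that add atoms: none
Why: Diazotisation turns the endo-NH2 on C5 into N2+, and the C4–C6 bond, the only σ-bond anti-periplanar to the endo C5–N bond, migrates to C5 as N2 leaves while the C6–O lone pair forms a silyloxocarbenium ion that loses its silyl group to water, giving the C6 ketone already conjugated with C7=C8. The closest known reaction type is the Tiffeneau–Demjanov ring expansion (semipinacol deamination of a β-amino alcohol derivative), run here against ring strain, which loss of N2 and formation of the C=O bond should pay for. The cyclobutane C4–C5–C10–C9 is closed by this suprafacial 1,2-alkyl shift (a bond migration, not an exo or endo cyclisation), and the same shift enlarges the five-membered ring C4–C6–C7–C8–C9 to the six-membered ring C4–C5–C6–C7–C8–C9. C5 is formed with inversion (C4 enters anti to nitrogen) and C4 migrates with retention, both dictated by the cage. The selectivity needed is migration of C4 rather than of the vinylic carbon C7 or of hydride from C10: the endo nucleofuge (fixed by the E-nitroalkene in step 12) aligns only C4, excludes π-participation by C7=C8 (which could assist only an exo leaving group) and leaves the endo C10–H syn, while the oxygen on C6 ensures that the migrating bond starts at C6.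

Compound list
1 | 2,2-dimethylpropane-1,3-diol | OCC(C)(C)CO | starting material
2 | allyl acetate | CC(=O)OCC=C | starting material
3 | (3R)-2,2-dimethylhex-5-ene-1,3-diol | C=CC[C@@H](O)C(C)(C)CO | intermediate
4 | (4R)-2,2,5,5-tetramethyl-4-(prop-2-en-1-yl)-1,3-dioxane | C=CC[C@H]1OC(C)(C)OCC1(C)C | intermediate
5 | ozonide of 4 (3-substituted 1,2,4-trioxolane) | O1OC(C[C@H]2OC(C)(C)OCC2(C)C)OC1 | intermediate
6 | 2-[(4R)-2,2,5,5-tetramethyl-1,3-dioxan-4-yl]acetaldehyde | O=CC[C@H]1OC(C)(C)OCC1(C)C | intermediate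
7 | 3-methylcyclopent-2-en-1-one | CC1=CC(=O)CC1 | starting material
8 | lithium 4-methylcyclopenta-1,4-dien-1-olate (α′-dienolate of 7) | [Li+].[O-]C1=CCC(C)=C1 | intermediate
9 | 1-methyl-3-(trimethylsilyloxy)cyclopenta-1,3-diene | CC1=CC(O[Si](C)(C)C)=CC1 | intermediate
10 | 5-{(1R)-1-hydroxy-2-[(4R)-2,2,5,5-tetramethyl-1,3-dioxan-4-yl]ethyl}-3-methylcyclopent-2-en-1-one (epimers at ring C5) | CC1=CC(=O)C(C1)[C@H](O)C[C@H]2OC(C)(C)OCC2(C)C | intermediate
11 | dilithium alkoxide dienolate of 10 | [Li+].[Li+].[O-]C1=C(CC(C)=C1)[C@H]([O-])C[C@H]2OC(C)(C)OCC2(C)C | intermediate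
12 | (5S)-5-{(1R)-1-hydroxy-2-[(4R)-2,2,5,5-tetramethyl-1,3-dioxan-4-yl]ethyl}-3,5-dimethylcyclopent-2-en-1-one | CC1=CC(=O)[C@@](C)(C1)[C@H](O)C[C@H]2OC(C)(C)OCC2(C)C | intermediate
13 | 3-methylbut-2-enoyl chloride | CC(C)=CC(Cl)=O | starting material
14 | (1R)-1-[(1S)-1,4-dimethyl-2-oxocyclopent-3-en-1-yl]-2-[(4R)-2,2,5,5-tetramethyl-1,3-dioxan-4-yl]ethyl 3-methylbut-2-enoate | CC1=CC(=O)[C@@](C)(C1)[C@H](OC(=O)C=C(C)C)C[C@H]2OC(C)(C)OCC2(C)C | intermediate
15 | (1R,3R)-1-[(1S)-1,4-dimethyl-2-oxocyclopent-3-en-1-yl]-3,5-dihydroxy-4,4-dimethylpentyl 3-methylbut-2-enoate | CC1=CC(=O)[C@@](C)(C1)[C@H](OC(=O)C=C(C)C)C[C@@H](O)C(C)(C)CO | intermediate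
16 | (1R,3R)-1-[(1S)-1,4-dimethyl-2-oxocyclopent-3-en-1-yl]-3-hydroxy-4,4-dimethyl-5-oxopentyl 3-methylbut-2-enoate | CC1=CC(=O)[C@@](C)(C1)[C@H](OC(=O)C=C(C)C)C[C@@H](O)C(C)(C)C=O | intermediate
17 | (E)-2-methylbut-2-enoyl chloride (tigloyl chloride) | C/C=C(\C)C(Cl)=O | starting material
18 | (3R,5R)-5-[(1S)-1,4-dimethyl-2-oxocyclopent-3-en-1-yl]-2,2-dimethyl-5-[(3-methylbut-2-enoyl)oxy]-1-oxopentan-3-yl (2E)-2-methylbut-2-enoate | CC1=CC(=O)[C@@](C)(C1)[C@H](OC(=O)C=C(C)C)C[C@@H](OC(=O)/C(C)=C/C)C(C)(C)C=O | intermediate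
19 | nitro alcohol (Henry adduct of 18, CH(OH)CH2NO2 in place of CHO, both carbinol epimers) | CC1=CC(=O)[C@@](C)(C1)[C@H](OC(=O)C=C(C)C)C[C@@H](OC(=O)/C(C)=C/C)C(C)(C)C(O)C[N+](=O)[O-] | intermediate
20 | methanesulfonate of 19 | CC1=CC(=O)[C@@](C)(C1)[C@H](OC(=O)C=C(C)C)C[C@@H](OC(=O)/C(C)=C/C)C(C)(C)C(OS(C)(=O)=O)C[N+](=O)[O-] | intermediate
21 | (1E,4R,6R)-6-[(1S)-1,4-dimethyl-2-oxocyclopent-3-en-1-yl]-3,3-dimethyl-6-[(3-methylbut-2-enoyl)oxy]-1-nitrohex-1-en-4-yl (2E)-2-methylbut-2-enoate | CC1=CC(=O)[C@@](C)(C1)[C@H](OC(=O)C=C(C)C)C[C@@H](OC(=O)/C(C)=C/C)C(C)(C)/C=C/[N+](=O)[O-] | intermediate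
22 | tert-butyldimethylsilyl dienol ether of 21 (1-silyloxy-3,5-dimethyl-5-alkylcyclopenta-1,3-diene; configuration as in SMILES) | CC1=C[C@](C)(C(O[Si](C)(C)C(C)(C)C)=C1)[C@H](OC(=O)C=C(C)C)C[C@@H](OC(=O)/C(C)=C/C)C(C)(C)/C=C/[N+](=O)[O-] | intermediate
23 | Diels–Alder adduct: norborn-5-ene with 1-OSi(tBu)Me2 (C6), 2-endo-NO2 (C5), 5-methyl (C8), 7-methyl syn to the alkene (C4); C7 and the 3-exo position joined by –CH(O-senecioyl)–CH2–CH(O-tigloyl)–CMe2–, both ester carbons (R); absolute configuration as in SMILES | C/C=C(\C)C(=O)O[C@@H]1C[C@@H](OC(=O)C=C(C)C)[C@@]2(C)[C@]3(O[Si](C)(C)C(C)(C)C)C=C(C)[C@H]2[C@@H]([C@H]3[N+](=O)[O-])C1(C)C | intermediate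
24 | endo-amine (NH2 in place of NO2 in 23) | C/C=C(\C)C(=O)O[C@@H]1C[C@@H](OC(=O)C=C(C)C)[C@@]2(C)[C@]3(O[Si](C)(C)C(C)(C)C)C=C(C)[C@H]2[C@@H]([C@H]3N)C1(C)C | intermediate
25 | endo-diazonium acetate of 24 | C/C=C(\C)C(=O)O[C@@H]1C[C@@H](OC(=O)C=C(C)C)[C@@]2(C)[C@]3(O[Si](C)(C)C(C)(C)C)C=C(C)[C@H]2[C@@H]([C@H]3[N+]#N)C1(C)C.CC(=O)[O-] | intermediate
26 | CNP0257816.1 (C1 tiglate, C3 senecioate of the longipinenone core) | C/C=C(\C)C(=O)O[C@@H]1C[C@@H](OC(=O)C=C(C)C)[C@@]2(C)[C@@H]3C(=O)C=C(C)[C@H]2[C@@H]3C1(C)C | target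

Total step count: 14. Longest linear sequence: 13 steps (steps 1–3 and 5–14; step 4 is a one-step side branch).

Steps most likely to fail

Step 14. Loss of N2 may run ahead of the anti-periplanar shift, so that a free norbornenyl cation forms; the better-overlapping vinylic C6–C7 bond could then migrate, or acetate could be captured. The fallback replaces the nitrogen nucleofuge by a sulfonate that leaves only under alkoxide push. It sets out from aldehyde 18: boryl olefination of the Takai type (CrCl2, Cl2CHB(pin), LiI, THF) should give the (E)-alkenyl pinacol boronate F1. Silyl dienol ether formation and cycloaddition as in step 12 (TBSOTf, Et3N; toluene, 110 °C) should give the endo-boronate cycloadduct F2, though the weaker polarisation of the boronate leaves regiocontrol more to sterics. Oxidation with NaBO3·4H2O (THF/H2O) converts C–B to C–O with retention to give the endo-alcohol F3, and MsCl/Et3N gives the endo-mesylate F4. TBAF (THF, 0 °C) then frees the bridgehead alkoxide, which drives the concerted semipinacol shift of C4 and returns to the route at 26.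

Step 12. The cycloaddition must close a seven-membered tether ring between two neopentyl-type carbons (C9 next to C4, C10 next to C11). If it is slow, the silyloxydiene may dimerise, hydrolyse or rest as the unreactive exocyclic dienol ether. The fallback is a stepwise polar annulation from 21: DBU (MeCN, 0 °C → rt) forms the linear dienolate, whose γ-carbon C9 adds to the nitroalkene in an intramolecular vinylogous Michael addition to give the bicyclic nitro enone F5. TBSOTf/Et3N then converts the nitro group into its silyl nitronate and activates the C6 carbonyl; intramolecular nitro-aldol closure with O-silylation returns to the route at 23.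

Step 6. The lithium aldolate may undergo retro-aldol cleavage before or after C-methylation, and facial control in the ketone dianion may be incomplete. The fallback sets C4 at the ester level, where this alkylation is classical, and builds the cyclopentenone afterwards. It sets out from aldehyde 6: Mukaiyama aldol addition of 1-methoxy-1-(trimethylsilyloxy)ethene (BF3·OEt2, −78 °C) should give the 1,3-anti hydroxy ester F6. Fráter–Seebach alkylation (LiN(iPr)2, 2.2 equiv; 3-bromo-2-methylprop-1-ene) gives the anti methallyl ester F7, and a second one (LiN(iPr)2, 2.2 equiv; MeI) gives the quaternary ester F8 with methyl anti to the hydroxyl. LiCH2SiMe3 followed by MeOH converts the ester into the methyl ketone F9, and ozonolysis (O3; Me2S) of the methallyl group gives the 1,4-diketone F10. Intramolecular aldol condensation (KOH, MeOH) then closes the cyclopentenone and returns to the route at 12.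

Further compounds
F1 | step 14 | (E)-alkenyl pinacol boronate (B(pin) in place of NO2 in 21) | CC1=CC(=O)[C@@](C)(C1)[C@H](OC(=O)C=C(C)C)C[C@@H](OC(=O)/C(C)=C/C)C(C)(C)/C=C/B1OC(C)(C)C(C)(C)O1
F2 | step 14 | endo-boronate cycloadduct (B(pin) in place of NO2 in 23) | C/C=C(\C)C(=O)O[C@@H]1C[C@@H](OC(=O)C=C(C)C)[C@@]2(C)[C@]3(O[Si](C)(C)C(C)(C)C)C=C(C)[C@H]2[C@@H]([C@H]3B4OC(C)(C)C(C)(C)O4)C1(C)C
F3 | step 14 | endo-alcohol (OH in place of NO2 in 23) | C/C=C(\C)C(=O)O[C@@H]1C[C@@H](OC(=O)C=C(C)C)[C@@]2(C)[C@]3(O[Si](C)(C)C(C)(C)C)C=C(C)[C@H]2[C@@H]([C@H]3O)C1(C)C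
F4 | step 14 | endo-mesylate of F3 | C/C=C(\C)C(=O)O[C@@H]1C[C@@H](OC(=O)C=C(C)C)[C@@]2(C)[C@]3(O[Si](C)(C)C(C)(C)C)C=C(C)[C@H]2[C@@H]([C@H]3OS(C)(=O)=O)C1(C)C
F5 | step 12 | bicyclic nitro enone (C9–C10 bond formed, CH2NO2 on C10, cyclopentenone retained) | C/C=C(\C)C(=O)O[C@@H]1C[C@@H](OC(=O)C=C(C)C)[C@@]2(C)C(=O)C=C(C)[C@H]2[C@@H](C[N+](=O)[O-])C1(C)C
F6 | step 6 | methyl (3R)-3-hydroxy-4-[(4R)-2,2,5,5-tetramethyl-1,3-dioxan-4-yl]butanoate | COC(=O)C[C@H](O)C[C@H]1OC(C)(C)OCC1(C)C
F7 | step 6 | anti 2-(2-methylprop-2-en-1-yl) derivative of F6 | COC(=O)[C@H](CC(C)=C)[C@H](O)C[C@H]1OC(C)(C)OCC1(C)C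
F8 | step 6 | 2-methyl-2-(2-methylprop-2-en-1-yl) derivative of F6 (methyl anti to OH) | COC(=O)[C@@](C)(CC(C)=C)[C@H](O)C[C@H]1OC(C)(C)OCC1(C)C
F9 | step 6 | methyl ketone from F8 (acetyl in place of CO2Me) | CC(=O)[C@@](C)(CC(C)=C)[C@H](O)C[C@H]1OC(C)(C)OCC1(C)C
F10 | step 6 | 1,4-diketone from F9 (2-oxopropyl in place of methallyl) | CC(=O)[C@@](C)(CC(C)=O)[C@H](O)C[C@H]1OC(C)(C)OCC1(C)C
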